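**Plan**
- Retrosynthetic cuts: first the enone Cα=Cβ bond (aldol condensation), then the C5–acetyl bond, then the C2–C3 bond of the dihydrofuran, and last the aryl O–CH2 ether bond.
- Enabling feature: in the dihydrofuran ring, C3 is an unsubstituted benzylic CH2 and C2 is an ether CH between O1 and a quaternary carbinol carbon. C2–C3 can therefore come from an aryl carbene at C3 that inserts into the O–CH2 of an aryl 2-silyloxy-2-methylpropyl ether.
- Forward order: catalogue phenol 1 is alkylated with 2,2-dimethyloxirane, silylated and converted into tosylhydrazone 6. The dihydrofuran (the only ring made; the chroman is bought) closes in step 4.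
- C5 is then brominated and acetylated, both protecting groups are removed, and the chroman aldehyde is joined last.
- Stereochemistry: the single stereocentre C2 (R) is set in step 4 by a chiral cobalt(II) porphyrin. The E-alkene is the thermodynamic outcome of the final aldol dehydration.

Key step: step 4

Assumption: of the two antipodes of the chiral porphyrin ligand, the one that leads to (R)-8 is to be identified in a pilot run and used throughout.

**Step 1**
Reactants: 1 4-(benzyloxy)-2-hydroxybenzaldehyde; 2 2,2-dimethyloxirane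
Product: 3 4-(benzyloxy)-2-(2-hydroxy-2-methylpropoxy)benzaldehyde
Conditions: K2CO3 (1 equiv), 2 (3 equiv), DMF, 100 °C, sealed tube
Reagents that add atoms: none
Why: Base-mediated SN2 ring opening of an epoxide by a phenoxide takes place at the unsubstituted CH2 terminus of 2, which gives the aryl 2-hydroxy-2-methylpropyl ether while the non-enolisable aldehyde and the benzyl ether are inert to carbonate.

**Step 2**
Reactants: 3 4-(benzyloxy)-2-(2-hydroxy-2-methylpropoxy)benzaldehyde
Product: 4 4-(benzyloxy)-2-[2-methyl-2-(triethylsilyloxy)propoxy]benzaldehyde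
Conditions: TESOTf, 2,6-lutidine, CH2Cl2, −78 to 0 °C
Reagents that add atoms: triethylsilyl trifluoromethanesulfonate, CC[Si](CC)(CC)OS(=O)(=O)C(F)(F)F
Why: Silyl ether protection with a silyl triflate and a hindered pyridine base is fast even for tertiary alcohols at low temperature and leaves the non-enolisable aryl aldehyde untouched, so the hydroxyl is masked before the diazo chemistry.

**Step 3**
Reactants: 4 4-(benzyloxy)-2-[2-methyl-2-(triethylsilyloxy)propoxy]benzaldehyde; 5 p-toluenesulfonohydrazide
Product: 6 (E)-N'-{4-(benzyloxy)-2-[2-methyl-2-(triethylsilyloxy)propoxy]benzylidene}-4-methylbenzenesulfonohydrazide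
Conditions: 5 (1.05 equiv), MeOH, rt
Reagents that add atoms: none
Why: N-Tosylhydrazone formation from an aryl aldehyde and a sulfonyl hydrazide proceeds without catalyst in methanol and should deliver the crystalline E-hydrazone, the near-neutral medium sparing the tertiary silyl ether.

**Step 4**
Reactants: 6 (E)-N'-{4-(benzyloxy)-2-[2-methyl-2-(triethylsilyloxy)propoxy]benzylidene}-4-methylbenzenesulfonohydrazide
Product: 8 (R)-6-(benzyloxy)-2-[2-(triethylsilyloxy)propan-2-yl]-2,3-dihydrobenzofuran, via aryldiazomethane 7 (not isolated)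
Conditions: Cs2CO3 (2 equiv), Co(II) complex of a D2-symmetric chiral amidoporphyrin (3 mol %), toluene, 40 °C, N2
Reagents that add atoms: none
Why: Caesium carbonate converts the tosylhydrazone into aryldiazomethane 7 (Bamford–Stevens release), which the cobalt(II) metalloradical captures with loss of N2 as an α-cobalt(III) benzyl radical; this abstracts a hydrogen atom from the ArO–CH2 group through a six-membered transition state, and the resulting α-alkoxyalkyl radical displaces cobalt at the benzylic carbon to form C2–C3. The closest known reaction type is the cobalt-porphyrin-catalysed enantioselective radical 1,5-C–H alkylation with aryl aldehyde tosylhydrazones that furnishes 2-substituted five-membered benzo-fused heterocycles. The dihydrofuran ring closes by a 5-exo-tet radical substitution, the net result being a 1,5 C–H insertion. The C2 stereocentre is controlled by the catalyst alone: the chiral amide-lined pocket of the porphyrin selects one of the two enantiotopic O–CH2 hydrogens and holds the short-lived radical so that C–C bond formation follows on the same face, which should give R with the matching ligand antipode. The step needs site selectivity and suppression of azine and stilbene formation; the ether oxygen weakens the only C–H bonds in a 1,5 relation to the carbene carbon, the neighbouring carbinol carbon is quaternary and silylated so that neither a 1,2-hydride shift nor O–H insertion can compete, and slow diazo release from the sparingly soluble hydrazone salt keeps its concentration low.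

**Step 5**
Reactants: 8 (R)-6-(benzyloxy)-2-[2-(triethylsilyloxy)propan-2-yl]-2,3-dihydrobenzofuran
Product: 9 (R)-6-(benzyloxy)-5-bromo-2-[2-(triethylsilyloxy)propan-2-yl]-2,3-dihydrobenzofuran
Conditions: NBS (1.05 equiv), MeCN, 0 °C, dark
Reagents that add atoms: N-bromosuccinimide, O=C1CCC(=O)N1Br
Why: Electrophilic aromatic bromination should go to C5 alone, because this carbon is para to O1 and ortho to the benzyloxy group, whereas C7 is crowded between two oxygens, C4 is meta to both, and the pendant phenyl ring is not activated.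

**Step 6**
Reactants: 9 (R)-6-(benzyloxy)-5-bromo-2-[2-(triethylsilyloxy)propan-2-yl]-2,3-dihydrobenzofuran
Product: 11 1-{(R)-6-(benzyloxy)-2-[2-(triethylsilyloxy)propan-2-yl]-2,3-dihydrobenzofuran-5-yl}ethan-1-one, via aryllithium 10 (not isolated)
Conditions: n-BuLi, THF, −78 °C; then MeC(O)N(OMe)Me, −78 to 0 °C; aq NH4Cl
Reagents that add atoms: N-methoxy-N-methylacetamide, CON(C)C(C)=O
Why: Bromine–lithium exchange at −78 °C is faster than deprotonation next to the ether oxygens, and the aryllithium adds once to the Weinreb amide because the chelated tetrahedral adduct only collapses to the methyl ketone on work-up (Weinreb ketone synthesis).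

**Step 7**
Reactants: 11 1-{(R)-6-(benzyloxy)-2-[2-(triethylsilyloxy)propan-2-yl]-2,3-dihydrobenzofuran-5-yl}ethan-1-one
Product: 12 1-{(R)-6-hydroxy-2-[2-(triethylsilyloxy)propan-2-yl]-2,3-dihydrobenzofuran-5-yl}ethan-1-one
Conditions: H2 (1 atm), 10% Pd/C, EtOAc, rt
Reagents that add atoms: none
Why: Catalytic hydrogenolysis of an aryl benzyl ether over palladium is much faster than reduction of the electron-rich aryl ketone, and neither the silyl ether nor the non-benzylic C2–O bond is cleaved, so the stereocentre is untouched.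

**Step 8**
Reactants: 12 1-{(R)-6-hydroxy-2-[2-(triethylsilyloxy)propan-2-yl]-2,3-dihydrobenzofuran-5-yl}ethan-1-one
Product: 13 1-[(R)-6-hydroxy-2-(2-hydroxypropan-2-yl)-2,3-dihydrobenzofuran-5-yl]ethan-1-one
Conditions: HF·pyridine, pyridine/THF, 0 °C to rt
Reagents that add atoms: none
Why: Fluoride-driven cleavage of the Si–O bond (desilylation) frees the tertiary alcohol under buffered conditions that neither ionise the carbinol nor open the dihydrofuran.

**Step 9**
Reactants: 13 1-[(R)-6-hydroxy-2-(2-hydroxypropan-2-yl)-2,3-dihydrobenzofuran-5-yl]ethan-1-one; 14 2,2-dimethylchroman-6-carbaldehyde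
Product: 15 (E)-3-(2,2-dimethylchroman-6-yl)-1-[(R)-6-hydroxy-2-(2-hydroxypropan-2-yl)-2,3-dihydrobenzofuran-5-yl]prop-2-en-1-one
Conditions: KOH (50% aq, excess), EtOH, 0 °C to rt; then dilute HCl to pH 5–6
Reagents that add atoms: none
Why: In this Claisen–Schmidt condensation the methyl ketone enolate adds to the non-enolisable aldehyde and E1cB loss of water gives the conjugated enone as the more stable E isomer, while C2 is not at risk because C3 stands meta to the acyl group and carries no acidified hydrogen.

**Compound list**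
1 | 4-(benzyloxy)-2-hydroxybenzaldehyde | O=Cc1ccc(OCc2ccccc2)cc1O | starting material
2 | 2,2-dimethyloxirane | CC1(C)CO1 | starting material
3 | 4-(benzyloxy)-2-(2-hydroxy-2-methylpropoxy)benzaldehyde | O=Cc1ccc(OCc2ccccc2)cc1OCC(C)(C)O | intermediate
4 | 4-(benzyloxy)-2-[2-methyl-2-(triethylsilyloxy)propoxy]benzaldehyde | O=Cc1ccc(OCc2ccccc2)cc1OCC(C)(C)O[Si](CC)(CC)CC | intermediate
5 | p-toluenesulfonohydrazide | Cc1ccc(cc1)S(=O)(=O)NN | starting material
6 | (E)-N'-{4-(benzyloxy)-2-[2-methyl-2-(triethylsilyloxy)propoxy]benzylidene}-4-methylbenzenesulfonohydrazide | Cc1ccc(cc1)S(=O)(=O)N/N=C/c1ccc(OCc2ccccc2)cc1OCC(C)(C)O[Si](CC)(CC)CC | intermediate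
7 | 4-(benzyloxy)-1-(diazomethyl)-2-[2-methyl-2-(triethylsilyloxy)propoxy]benzene | [N-]=[N+]=Cc1ccc(OCc2ccccc2)cc1OCC(C)(C)O[Si](CC)(CC)CC | intermediate (not isolated)
8 | (R)-6-(benzyloxy)-2-[2-(triethylsilyloxy)propan-2-yl]-2,3-dihydrobenzofuran | C(c1ccccc1)Oc1ccc2c(c1)O[C@@H](C(C)(C)O[Si](CC)(CC)CC)C2 | intermediate
9 | (R)-6-(benzyloxy)-5-bromo-2-[2-(triethylsilyloxy)propan-2-yl]-2,3-dihydrobenzofuran | Brc1cc2c(cc1OCc1ccccc1)O[C@@H](C(C)(C)O[Si](CC)(CC)CC)C2 | intermediate
10 | {(R)-6-(benzyloxy)-2-[2-(triethylsilyloxy)propan-2-yl]-2,3-dihydrobenzofuran-5-yl}lithium | [Li]c1cc2c(cc1OCc1ccccc1)O[C@@H](C(C)(C)O[Si](CC)(CC)CC)C2 | intermediate (not isolated)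
11 | 1-{(R)-6-(benzyloxy)-2-[2-(triethylsilyloxy)propan-2-yl]-2,3-dihydrobenzofuran-5-yl}ethan-1-one | CC(=O)c1cc2c(cc1OCc1ccccc1)O[C@@H](C(C)(C)O[Si](CC)(CC)CC)C2 | intermediate
12 | 1-{(R)-6-hydroxy-2-[2-(triethylsilyloxy)propan-2-yl]-2,3-dihydrobenzofuran-5-yl}ethan-1-one | CC(=O)c1cc2c(cc1O)O[C@@H](C(C)(C)O[Si](CC)(CC)CC)C2 | intermediate
13 | 1-[(R)-6-hydroxy-2-(2-hydroxypropan-2-yl)-2,3-dihydrobenzofuran-5-yl]ethan-1-one | CC(=O)c1cc2c(cc1O)O[C@@H](C(C)(C)O)C2 | intermediate
14 | 2,2-dimethylchroman-6-carbaldehyde | CC1(C)CCc2cc(C=O)ccc2O1 | starting material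
15 | (E)-3-(2,2-dimethylchroman-6-yl)-1-[(R)-6-hydroxy-2-(2-hydroxypropan-2-yl)-2,3-dihydrobenzofuran-5-yl]prop-2-en-1-one | CC1(C)CCc2cc(/C=C/C(=O)c3cc4c(cc3O)O[C@@H](C(C)(C)O)C4)ccc2O1 | target

**Step count**
Total steps: 9. Longest linear sequence: 9 steps (1 to 15); aldehyde 14 enters in the last step.

**Steps most likely to fail**

Step 4. Bimolecular consumption of the diazo intermediate (azine formation, carbene dimerisation) may outrun the hindered intramolecular hydrogen abstraction, or the catalyst pocket may discriminate the two enantiotopic hydrogens poorly. The fallback sets out from 1 and comes back at 8; it forms C2–C3 by aldol condensation and takes the configuration from a resolution. Rap–Stoermer condensation of 1 with ethyl bromoacetate (K2CO3, DMF, 110 °C) should give ethyl 6-(benzyloxy)benzofuran-2-carboxylate F1. Magnesium in methanol would reduce its C2=C3 bond with ester exchange to racemic methyl 6-(benzyloxy)-2,3-dihydrobenzofuran-2-carboxylate F2. Separation of the enantiomers on a chiral stationary phase would provide methyl (R)-6-(benzyloxy)-2,3-dihydrobenzofuran-2-carboxylate F3. Excess MeMgBr (THF, −20 °C) would turn the ester into (R)-2-[6-(benzyloxy)-2,3-dihydrobenzofuran-2-yl]propan-2-ol F4, and silylation under the conditions of step 2 returns to 8.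

Step 9. Enolisation of the phenoxide-bearing ketone towards an electron-rich aldehyde may be sluggish, and the 2'-hydroxychalcone may close by conjugate addition to the flavanone during a long reaction or on work-up. The fallback sets out from 12 and comes back at 15, with the phenol masked during the condensation. Sodium hydride and chloromethyl methyl ether (THF, 0 °C) would convert 12 into 1-{(R)-6-(methoxymethoxy)-2-[2-(triethylsilyloxy)propan-2-yl]-2,3-dihydrobenzofuran-5-yl}ethan-1-one F5. Claisen–Schmidt condensation with 14 (KOH, EtOH, rt) would give (E)-3-(2,2-dimethylchroman-6-yl)-1-{(R)-6-(methoxymethoxy)-2-[2-(triethylsilyloxy)propan-2-yl]-2,3-dihydrobenzofuran-5-yl}prop-2-en-1-one F6. HCl in methanol at rt would then remove the acetal and the silyl ether together and arrive at 15.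

Step 6. Proton transfer to the aryllithium, from the benzylic OCH2 group or from the α-hydrogens of the acetamide, may lead to debromination instead of acylation. The fallback sets out from 9 and comes back at 11, replacing the organolithium by a palladium-catalysed coupling. Stille coupling of 9 with tributyl(1-ethoxyvinyl)stannane (PdCl2(PPh3)2, toluene, 100 °C) would give (R)-6-(benzyloxy)-5-(1-ethoxyvinyl)-2-[2-(triethylsilyloxy)propan-2-yl]-2,3-dihydrobenzofuran F7. Brief hydrolysis of the enol ether (1 M HCl, THF, 0 °C), which is much faster than loss of the tertiary silyl ether, returns to 11.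

**Further compounds**
F1 | step 4 | ethyl 6-(benzyloxy)benzofuran-2-carboxylate | CCOC(=O)c1cc2ccc(OCc3ccccc3)cc2o1
F2 | step 4 | racemic methyl 6-(benzyloxy)-2,3-dihydrobenzofuran-2-carboxylate | COC(=O)C1Cc2ccc(OCc3ccccc3)cc2O1
F3 | step 4 | methyl (R)-6-(benzyloxy)-2,3-dihydrobenzofuran-2-carboxylate | C(c1ccccc1)Oc1ccc2c(c1)O[C@@H](C(=O)OC)C2
F4 | step 4 | (R)-2-[6-(benzyloxy)-2,3-dihydrobenzofuran-2-yl]propan-2-ol | C(c1ccccc1)Oc1ccc2c(c1)O[C@@H](C(C)(C)O)C2
F5 | step 9 | 1-{(R)-6-(methoxymethoxy)-2-[2-(triethylsilyloxy)propan-2-yl]-2,3-dihydrobenzofuran-5-yl}ethan-1-one | CC(=O)c1cc2c(cc1OCOC)O[C@@H](C(C)(C)O[Si](CC)(CC)CC)C2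
F6 | step 9 | (E)-3-(2,2-dimethylchroman-6-yl)-1-{(R)-6-(methoxymethoxy)-2-[2-(triethylsilyloxy)propan-2-yl]-2,3-dihydrobenzofuran-5-yl}prop-2-en-1-one | CC1(C)CCc2cc(/C=C/C(=O)c3cc4c(cc3OCOC)O[C@@H](C(C)(C)O[Si](CC)(CC)CC)C4)ccc2O1
F7 | step 6 | (R)-6-(benzyloxy)-5-(1-ethoxyvinyl)-2-[2-(triethylsilyloxy)propan-2-yl]-2,3-dihydrobenzofuran | CCOC(=C)c1cc2c(cc1OCc1ccccc1)O[C@@H](C(C)(C)O[Si](CC)(CC)CC)C2
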